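## Retrosynthetic overview

1. The target is reached from its O-allyl-protected form 16 by Pd(0) deallylation; 16 comes from the primary alcohol 15 by Mitsunobu etherification with eugenol.
2. Key disconnection of 15: the C2–C3 and O1–C2 bonds in one [4+1] annulation. The vanillyl carbon, natively an electrophile, is used as a nucleophile in the form of a chiral benzylic sulfonium ylide (a reversed-polarity d1 synthon) and joined to the electrophilic exocyclic carbon of an o-quinone methide.
3. The o-quinone methide is released by fluoride from the silyl-protected aryl oxirane 4, which comes from eugenol by ortho-formylation, silylation and Corey–Chaykovsky epoxidation.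
4. The ylide precursor 10 comes from vanillyl alcohol and C2-symmetric (2S,5S)-2,5-dimethylthiolane, itself made from (2R,5R)-hexane-2,5-diol.
5. Ring order: both benzene rings are bought; the oxirane of step 3 is sacrificial; the dihydrofuran ring is the only ring built (step 8).

Assumption: the C2-symmetric thiolane ylide shows the same facial preference toward the o-quinone methide as toward aldehydes ((2R,5R)-sulfide gives (S,S)-stilbene oxide), so the (2S,5S)-sulfide is chosen to give 2S.

## Route

Step 1
Reactants: 1 eugenol
Product: 2 5-allyl-2-hydroxy-3-methoxybenzaldehyde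
Conditions: MgCl2, Et3N, (CH2O)n, MeCN, reflux; then 1 M HCl
Reagents that add atoms: paraformaldehyde (formaldehyde), C=O
Why: Casnati–Skattebøl ortho-formylation: the magnesium phenoxide delivers formaldehyde only to the free ortho position (C6) and a second formaldehyde oxidises the benzylic alkoxide by hydride transfer, while the allyl group is untouched.

Step 2
Reactants: 2 5-allyl-2-hydroxy-3-methoxybenzaldehyde
Product: 3 5-allyl-2-[(tert-butyldimethylsilyl)oxy]-3-methoxybenzaldehyde
Conditions: TBSCl, imidazole, DMF, rt
Reagents that add atoms: tert-butyldimethylsilyl chloride, CC(C)(C)[Si](C)(C)Cl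
Why: Standard imidazole-promoted silylation of a phenol; the silyl ether is the fluoride-sensitive trigger needed in step 8.

Step 3
Reactants: 3 5-allyl-2-[(tert-butyldimethylsilyl)oxy]-3-methoxybenzaldehyde
Product: 4 racemic 2-{5-allyl-2-[(tert-butyldimethylsilyl)oxy]-3-methoxyphenyl}oxirane
Conditions: Me3S+ I−, KHMDS, THF, −20 → 0 °C; Et3N-deactivated silica
Reagents that add atoms: trimethylsulfonium iodide, C[S+](C)C.[I-]
Why: Johnson–Corey–Chaykovsky epoxidation: dimethylsulfonium methylide adds to the aldehyde and the betaine closes 3-exo-tet faster than an O-to-O silyl shift, KHMDS being too weak to deprotonate the allylic CH2; the new stereocentre is racemic and is erased in step 8.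

Step 4
Reactants: 5 (2R,5R)-hexane-2,5-diol
Product: 6 (2R,5R)-hexane-2,5-diyl dimethanesulfonate
Conditions: MsCl, Et3N, CH2Cl2, −20 → 0 °C
Reagents that add atoms: methanesulfonyl chloride, CS(=O)(=O)Cl
Why: Mesylation of the secondary alcohols proceeds with retention because no C–O bond is broken.

Step 5
Reactants: 6 (2R,5R)-hexane-2,5-diyl dimethanesulfonate
Product: 7 (2S,5S)-2,5-dimethylthiolane
Conditions: Na2S·9H2O, DMSO, rt; distil
Reagents that add atoms: sodium sulfide, [Na+].[Na+].[S-2]
Why: Double SN2 displacement by sulfide (intermolecular, then intramolecular 5-exo-tet) inverts both centres and gives the C2-symmetric (2S,5S)-thiolane.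

Step 6
Reactants: 8 vanillyl alcohol
Product: 9 [4-(allyloxy)-3-methoxyphenyl]methanol
Conditions: allyl bromide, K2CO3, acetone, reflux
Reagents that add atoms: allyl bromide, C=CCBr
Why: Williamson etherification: carbonate deprotonates only the phenol (pKa about 10), so O-allylation is chemoselective over the benzylic alcohol.

Step 7
Reactants: 9 [4-(allyloxy)-3-methoxyphenyl]methanol; 7 (2S,5S)-2,5-dimethylthiolane
Product: 10 (2S,5S)-1-[4-(allyloxy)-3-methoxybenzyl]-2,5-dimethylthiolan-1-ium tetrafluoroborate
Conditions: 7 (1.5 equiv), HBF4·OEt2 (1.0 equiv), CH2Cl2, 0 °C → rt; precipitate with Et2O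
Reagents that add atoms: tetrafluoroboric acid diethyl etherate (supplies the BF4 counter-ion), [H+].F[B-](F)(F)F
Why: Acid-promoted dehydrative S-alkylation (SN1): the 4-alkoxy-3-methoxybenzyl cation is captured by the excess sulfide, and because the thiolane is C2-symmetric only one sulfonium stereoisomer can form.

Step 8
Reactants: 4 racemic 2-{5-allyl-2-[(tert-butyldimethylsilyl)oxy]-3-methoxyphenyl}oxirane; 10 (2S,5S)-1-[4-(allyloxy)-3-methoxybenzyl]-2,5-dimethylthiolan-1-ium tetrafluoroborate
Product: 15 [(2S,3R)-5-allyl-2-[4-(allyloxy)-3-methoxyphenyl]-7-methoxy-2,3-dihydrobenzofuran-3-yl]methanol, via epoxy phenoxide 11 (not isolated), via o-quinone methide 12 (not isolated), via sulfonium ylide 13 (not isolated), via betaine 14 (not isolated)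
Conditions: 10 (1.3 equiv), CsF (3 equiv), 18-crown-6 (cat.), MeCN–CH2Cl2, −20 °C → rt; aq. NH4Cl; chromatography (removes any cis isomer), recrystallise
Reagents that add atoms: none
Why: Proposed new method: fluoride unmasks the phenoxide, which opens the adjacent oxirane to the o-quinone methide alkoxide; this alkoxide deprotonates 10 to the benzylic sulfonium ylide (the vanillyl carbon in reversed polarity), which adds 1,4 to the quinone methide to form C2–C3 between two natively electrophilic carbons, and the rearomatised phenoxide then displaces the sulfide at C2 by SN2 (5-exo-tet); the closest known reactions are the trans-selective [4+1] annulations of sulfur ylides with o-quinone methides generated by base from 2-(1-tosylalkyl)phenols and the epoxidations of aldehydes with C2-symmetric thiolane benzyl ylides; C2 is set by the thiolane (attack on the ylide face remote from the cis-methyl, then inversion in the ring closure, giving 2S) and C3 by the less hindered anti approach that leads to the trans ring (3R).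

Step 9
Reactants: 15 [(2S,3R)-5-allyl-2-[4-(allyloxy)-3-methoxyphenyl]-7-methoxy-2,3-dihydrobenzofuran-3-yl]methanol; 1 eugenol
Product: 16 (2S,3R)-5-allyl-3-[(4-allyl-2-methoxyphenoxy)methyl]-2-[4-(allyloxy)-3-methoxyphenyl]-7-methoxy-2,3-dihydrobenzofuran
Conditions: PPh3, DIAD, THF, 0 °C → rt
Reagents that add atoms: none
Why: Mitsunobu etherification of the primary alcohol with eugenol (pKa about 10) forms the aryl ether under neutral conditions without touching C2 or C3.

Step 10
Reactants: 16 (2S,3R)-5-allyl-3-[(4-allyl-2-methoxyphenoxy)methyl]-2-[4-(allyloxy)-3-methoxyphenyl]-7-methoxy-2,3-dihydrobenzofuran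
Product: 17 4-[(2S,3R)-5-allyl-3-[(4-allyl-2-methoxyphenoxy)methyl]-7-methoxy-2,3-dihydrobenzofuran-2-yl]-2-methoxyphenol (CNP0138854.1)
Conditions: Pd(PPh3)4 (5 mol %), morpholine, THF, rt
Reagents that add atoms: none
Why: Tsuji–Trost deallylation: Pd(0) ionises only the aryl allyl ether to a π-allyl complex that morpholine captures, the two C-allyl groups and the benzylic ether stereocentres being inert under these neutral conditions.

## Compound list

1 | eugenol (4-allyl-2-methoxyphenol) | C=CCc1ccc(O)c(OC)c1 | starting material
2 | 5-allyl-2-hydroxy-3-methoxybenzaldehyde | C=CCc1cc(OC)c(O)c(C=O)c1 | intermediate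
3 | 5-allyl-2-[(tert-butyldimethylsilyl)oxy]-3-methoxybenzaldehyde | C=CCc1cc(OC)c(O[Si](C)(C)C(C)(C)C)c(C=O)c1 | intermediate
4 | racemic 2-{5-allyl-2-[(tert-butyldimethylsilyl)oxy]-3-methoxyphenyl}oxirane | C=CCc1cc(OC)c(O[Si](C)(C)C(C)(C)C)c(C2CO2)c1 | intermediate
5 | (2R,5R)-hexane-2,5-diol | C[C@@H](O)CC[C@@H](C)O | starting material
6 | (2R,5R)-hexane-2,5-diyl dimethanesulfonate | C[C@@H](OS(C)(=O)=O)CC[C@@H](C)OS(C)(=O)=O | intermediate
7 | (2S,5S)-2,5-dimethylthiolane | C[C@H]1CC[C@H](C)S1 | intermediate
8 | vanillyl alcohol (4-hydroxy-3-methoxybenzyl alcohol) | OCc1ccc(O)c(OC)c1 | starting material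
9 | [4-(allyloxy)-3-methoxyphenyl]methanol | OCc1ccc(OCC=C)c(OC)c1 | intermediate
10 | (2S,5S)-1-[4-(allyloxy)-3-methoxybenzyl]-2,5-dimethylthiolan-1-ium tetrafluoroborate | C[C@H]1CC[C@H](C)[S+]1Cc1ccc(OCC=C)c(OC)c1.F[B-](F)(F)F | intermediate
11 | racemic 4-allyl-2-methoxy-6-(oxiran-2-yl)phenol (present as its caesium phenoxide) | C=CCc1cc(OC)c(O)c(C2CO2)c1 | intermediate
12 | 4-allyl-6-(2-hydroxyethylidene)-2-methoxycyclohexa-2,4-dien-1-one (o-quinone methide) | C=CCC1=CC(=CCO)C(=O)C(OC)=C1 | intermediate
13 | [4-(allyloxy)-3-methoxyphenyl][(2S,5S)-2,5-dimethylthiolan-1-ium-1-yl]methanide (sulfonium ylide) | C[C@H]1CC[C@H](C)[S+]1[CH-]c1ccc(OCC=C)c(OC)c1 | intermediate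
14 | 4-allyl-2-{(1R,2R)-1-[4-(allyloxy)-3-methoxyphenyl]-1-[(2S,5S)-2,5-dimethylthiolan-1-ium-1-yl]-3-hydroxypropan-2-yl}-6-methoxyphenolate (betaine) | C=CCc1cc(OC)c([O-])c(c1)[C@H](CO)[C@H](c1ccc(OCC=C)c(OC)c1)[S+]1[C@@H](C)CC[C@@H]1C | intermediate
15 | [(2S,3R)-5-allyl-2-[4-(allyloxy)-3-methoxyphenyl]-7-methoxy-2,3-dihydrobenzofuran-3-yl]methanol | OC[C@H]1c2cc(CC=C)cc(OC)c2O[C@@H]1c1ccc(OCC=C)c(OC)c1 | intermediate
16 | (2S,3R)-5-allyl-3-[(4-allyl-2-methoxyphenoxy)methyl]-2-[4-(allyloxy)-3-methoxyphenyl]-7-methoxy-2,3-dihydrobenzofuran | C=CCc1ccc(OC[C@H]2c3cc(CC=C)cc(OC)c3O[C@@H]2c2ccc(OCC=C)c(OC)c2)c(OC)c1 | intermediate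
17 | 4-[(2S,3R)-5-allyl-3-[(4-allyl-2-methoxyphenoxy)methyl]-7-methoxy-2,3-dihydrobenzofuran-2-yl]-2-methoxyphenol | C=CCc1ccc(OC[C@H]2c3cc(CC=C)cc(OC)c3O[C@@H]2c2ccc(O)c(OC)c2)c(OC)c1 | target

## Step count and risks

Total steps: 10. Longest linear sequence: 6 (steps 1, 2, 3, 8, 9, 10 from eugenol; the branch 4, 5, 7, 8, 9, 10 from the diol is equally long).

Most likely to fail, in order:

**Step 8 (key cascade).** Possible problems: O-benzylation of the phenoxide by salt 10, oligomerisation of the o-quinone methide or its tautomerisation to a vinylphenol, and ee or trans:cis below expectation (85–95 % ee is typical for this ylide class). Any cis isomer must be separated, not epimerised, since epimerising its C2 would give the enantiomer of the target. The fallback sets out from 4 and comes back at 15. Compound 4 is desilylated with TBAF in THF–H2O at 0 °C in the presence of sodium p-toluenesulfinate and then formic acid, so that the o-quinone methide is intercepted and stored as the bench-stable sulfone racemic 4-allyl-2-(2-hydroxy-1-tosylethyl)-6-methoxyphenol F1. F1 and salt 10 are then stirred with Cs2CO3 in CH2Cl2 at rt; carbonate-induced loss of sulfinate releases the same o-quinone methide slowly into preformed ylide, and the annulation gives 15 without fluoride and without a free epoxy phenoxide.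

**Step 3 (epoxidation next to an aryl silyl ether).** The betaine alkoxide could take the silyl group from the neighbouring phenol oxygen and end as a 3-silyloxy-dihydrobenzofuran. The fallback sets out from 3 and comes back at 4. Salt-free Wittig methylenation (Ph3P=CH2, THF, 0 °C), which has no free alkoxide, gives the styrene tert-butyl(4-allyl-2-methoxy-6-vinylphenoxy)dimethylsilane F2. The conjugated alkene of F2 is then epoxidised chemoselectively with a Mn(salen)Cl catalyst and buffered NaOCl in CH2Cl2 at 0 °C (isolated terminal alkenes such as the allyl group are poor substrates for this catalyst) to give 4.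

**Step 7 (sulfonium salt from an electron-rich benzylic alcohol).** The benzylic cation may oligomerise by Friedel–Crafts reaction, or the salt may be too labile to isolate cleanly. The fallback sets out from 9 and comes back at 10. Alcohol 9 is converted with PBr3 in Et2O at 0 °C into 4-(allyloxy)-3-methoxybenzyl bromide F3, which is used crude to alkylate sulfide 7 in the presence of AgBF4 (acetone–CH2Cl2, 0 °C, dark); filtration from silver bromide and precipitation with Et2O give 10 by an SN2 route with no free cation.

## Further compounds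

F1 | step 8 | racemic 4-allyl-2-(2-hydroxy-1-tosylethyl)-6-methoxyphenol | C=CCc1cc(OC)c(O)c(C(CO)S(=O)(=O)c2ccc(C)cc2)c1
F2 | step 3 | tert-butyl(4-allyl-2-methoxy-6-vinylphenoxy)dimethylsilane | C=CCc1cc(OC)c(O[Si](C)(C)C(C)(C)C)c(C=C)c1
F3 | step 7 | 4-(allyloxy)-3-methoxybenzyl bromide | C=CCOc1ccc(CBr)cc1OC
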